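- Retrosynthesis: the eight O-benzyl groups come off first, then the interflavan C4–C8 bond is cut (upper flavan-4-yl cation plus benzylated epigallocatechin), then the C4 oxygen and the C2/C3 hydrogens are traced back to a flavone, and last the C3–C4 and O1–C8a bonds of the upper ring C are cut.
- Forward: ring C of the upper unit is closed first, at the flavone oxidation level, by a domino C-acylation/SNAr between an acetophenone enolate (O1–C2–C3 with ring B) and a 2-fluorobenzoyl chloride (C4, C4a, C8a of ring A); the lower unit is joined at C4 afterwards.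
- Enabling feature: C4 is bonded to C4a of ring A and lies ortho to C8a. As a carbonyl it is the acyl electrophile for C3 and activates C8a–F for displacement by the enolate oxygen O1; later, as a carbinol para to the 7-oxygen, it is the leaving group for the interflavan bond.
- Stereochemistry: C2 (S) comes from ligand-controlled asymmetric hydrogenation of the flavone; C4 (R) comes from attack of ring D on the flavan-4-yl cation anti to the C2 aryl group (2,4-trans); both centres of the lower unit come from (−)-epigallocatechin.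
- Helpers and their removal: fluoride is lost in the key step, the C2=C3 double bond and the C4 oxygen go in steps 3 and 5, and the benzyl ethers go in step 6.

Key step: step 2

Remark: 4-(benzyloxy)-2-fluorobenzoic acid, 3,4-bis(benzyloxy)acetophenone and (−)-epigallocatechin are taken as purchasable. The C4 carbinol configuration made in step 3 does not matter, because C4 becomes trigonal again in step 5.

**Route**

Step 1
Reactants: 1 4-(benzyloxy)-2-fluorobenzoic acid
Product: 2 4-(benzyloxy)-2-fluorobenzoyl chloride
Conditions: (COCl)2 (1.3 equiv), DMF (cat.), CH2Cl2, 0 °C → rt; volatiles removed, used crude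
Reagents that add atoms: oxalyl chloride, ClC(=O)C(=O)Cl
Why: Standard acid chloride formation through the chloroiminium species from DMF (Vilsmeier-type activation); the aryl fluoride and the benzyl ether are inert.

Step 2
Reactants: 2 4-(benzyloxy)-2-fluorobenzoyl chloride; 3 1-[3,4-bis(benzyloxy)phenyl]ethan-1-one
Product: 5 7-(benzyloxy)-2-[3,4-bis(benzyloxy)phenyl]-4H-chromen-4-one, via β-diketone 4 (not isolated)
Conditions: 3, LiN(SiMe3)2 (2.2 equiv), THF, −78 °C; then 2, −78 °C → rt; then DMF added, 90 °C, same flask
Reagents that add atoms: none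
Why: The lithium enolate of 3 is acylated at carbon by 2 in a crossed Claisen condensation, which forms the C3–C4 bond and leaves β-diketone 4 as its lithium enolate; enol ester from competing O-acylation is funnelled to the same diketonate by Baker–Venkataraman-type acyl transfer. On heating in THF/DMF the enolate oxygen on C2 adds to C8a and fluoride leaves from the Meisenheimer intermediate (intramolecular SNAr), which forms the O1–C8a bond. The closest known reaction type is the base-mediated cycloacylation of 2-halobenzoyl chlorides with ketone enolates or enamines to flavones, chromones and 4-quinolones. Ring C is the only ring closed, as a six-membered 4-pyranone by addition–elimination of oxygen at an aromatic carbon (exo with respect to the C8a–F bond that is broken). No stereocentre is created; C2 and C4 are left trigonal on purpose and are set in steps 3 and 5. The step needs C- rather than O-acylation (lithium enolate at low temperature plus the acyl-transfer convergence) and the right oxygen at the right carbon: the C4 oxygen would have to close a four-membered ring, C8a–F is the only leaving group and is activated by the ortho C4 carbonyl, and the benzyl ethers are inert to the base.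

Step 3
Reactants: 5 7-(benzyloxy)-2-[3,4-bis(benzyloxy)phenyl]-4H-chromen-4-one
Product: 7 (2S,4S)-7-(benzyloxy)-2-[3,4-bis(benzyloxy)phenyl]-3,4-dihydro-2H-chromen-4-ol, via (S)-flavanone 6 (not isolated)
Conditions: H2 (100 bar), Ru(cod)(2-methylallyl)2 (5 mol%), 1,3-bis[1-(naphthalen-1-yl)ethyl]imidazolinium tetrafluoroborate (10 mol%, the enantiomer that gives the 2S series), KOt-Bu (15 mol%), toluene, 25 °C, run until 6 is consumed
Reagents that add atoms: none
Why: Ruthenium–N-heterocyclic-carbene-catalysed asymmetric hydrogenation of the flavone C2=C3 bond, in which the chiral carbene ligand differentiates the two faces and should set C2 as S, followed by cis-selective hydrogenation of the C4 carbonyl of 6 under substrate control.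

Step 4
Reactants: 8 (−)-epigallocatechin
Product: 9 (2R,3R)-5,7-bis(benzyloxy)-2-[3,4,5-tris(benzyloxy)phenyl]-3,4-dihydro-2H-chromen-3-ol
Conditions: BnBr (5.5 equiv), K2CO3 (6 equiv), degassed DMF, N2, −10 °C → rt
Reagents that add atoms: benzyl bromide, BrCc1ccccc1
Why: Williamson etherification of the five phenols, which K2CO3 deprotonates while the aliphatic 3-OH stays free; the two existing stereocentres are not touched.

Step 5
Reactants: 7 (2S,4S)-7-(benzyloxy)-2-[3,4-bis(benzyloxy)phenyl]-3,4-dihydro-2H-chromen-4-ol; 9 (2R,3R)-5,7-bis(benzyloxy)-2-[3,4,5-tris(benzyloxy)phenyl]-3,4-dihydro-2H-chromen-3-ol (3–4 equiv)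
Product: 11 (2R,3R)-5,7-bis(benzyloxy)-8-{(2S,4R)-7-(benzyloxy)-2-[3,4-bis(benzyloxy)phenyl]-3,4-dihydro-2H-chromen-4-yl}-2-[3,4,5-tris(benzyloxy)phenyl]-3,4-dihydro-2H-chromen-3-ol, via flavan-4-yl cation 10 (not isolated)
Conditions: Me3SiOTf (0.2 equiv), 4 Å molecular sieves, CH2Cl2, −78 → −40 °C; Et3N quench; excess 9 recovered by chromatography
Reagents that add atoms: none
Why: Biomimetic SN1 Friedel–Crafts alkylation in which Me3SiOTf ionises the 4-ol, with loss of the C4 hydroxyl as water, to cation 10 (stabilised by ring A and its para 7-benzyloxy group) and ring D of 9 attacks through C8, the more nucleophilic and less hindered of its two free positions, on the face of C4 anti to the equatorial C2 aryl group, which should set C4 as R with the 2,4-trans relationship, while the excess of 9 suppresses self-condensation.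

Step 6
Reactants: 11 (2R,3R)-5,7-bis(benzyloxy)-8-{(2S,4R)-7-(benzyloxy)-2-[3,4-bis(benzyloxy)phenyl]-3,4-dihydro-2H-chromen-4-yl}-2-[3,4,5-tris(benzyloxy)phenyl]-3,4-dihydro-2H-chromen-3-ol
Product: 12 (2R,3R)-8-[(2S,4R)-2-(3,4-dihydroxyphenyl)-7-hydroxy-3,4-dihydro-2H-chromen-4-yl]-2-(3,4,5-trihydroxyphenyl)-3,4-dihydro-2H-chromene-3,5,7-triol
Conditions: H2 (1 atm), Pd(OH)2/C (20 wt%), THF/MeOH/H2O, rt; filtration under N2, lyophilisation
Reagents that add atoms: none
Why: Hydrogenolysis of the eight benzyl aryl ethers under neutral, mild conditions that are standard for oligomeric flavan-3-ols and should leave the benzylic C2–O1 and C4–C8 bonds and all four stereocentres intact.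

**Compound list**

1 | 4-(benzyloxy)-2-fluorobenzoic acid | OC(=O)c1ccc(OCc2ccccc2)cc1F | starting material
2 | 4-(benzyloxy)-2-fluorobenzoyl chloride | ClC(=O)c1ccc(OCc2ccccc2)cc1F | intermediate
3 | 1-[3,4-bis(benzyloxy)phenyl]ethan-1-one | CC(=O)c1ccc(OCc2ccccc2)c(OCc2ccccc2)c1 | starting material
4 | 1-[4-(benzyloxy)-2-fluorophenyl]-3-[3,4-bis(benzyloxy)phenyl]propane-1,3-dione (present as its lithium enolate) | O=C(CC(=O)c1ccc(OCc2ccccc2)c(OCc2ccccc2)c1)c1ccc(OCc2ccccc2)cc1F | intermediate
5 | 7-(benzyloxy)-2-[3,4-bis(benzyloxy)phenyl]-4H-chromen-4-one | O=c1cc(-c2ccc(OCc3ccccc3)c(OCc3ccccc3)c2)oc2cc(OCc3ccccc3)ccc12 | intermediate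
6 | (2S)-7-(benzyloxy)-2-[3,4-bis(benzyloxy)phenyl]-2,3-dihydro-4H-chromen-4-one | O=C1C[C@@H](c2ccc(OCc3ccccc3)c(OCc3ccccc3)c2)Oc2cc(OCc3ccccc3)ccc21 | intermediate
7 | (2S,4S)-7-(benzyloxy)-2-[3,4-bis(benzyloxy)phenyl]-3,4-dihydro-2H-chromen-4-ol (2,4-cis) | c1ccccc1COc1ccc2c(c1)O[C@H](c1ccc(OCc3ccccc3)c(OCc3ccccc3)c1)C[C@@H]2O | intermediate
8 | (−)-epigallocatechin, (2R,3R)-2-(3,4,5-trihydroxyphenyl)-3,4-dihydro-2H-chromene-3,5,7-triol | Oc1cc(O)c2c(c1)O[C@H](c1cc(O)c(O)c(O)c1)[C@H](O)C2 | starting material
9 | (2R,3R)-5,7-bis(benzyloxy)-2-[3,4,5-tris(benzyloxy)phenyl]-3,4-dihydro-2H-chromen-3-ol | c1ccccc1COc1cc(OCc2ccccc2)c2c(c1)O[C@H](c1cc(OCc3ccccc3)c(OCc3ccccc3)c(OCc3ccccc3)c1)[C@H](O)C2 | intermediate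
10 | (2S)-7-(benzyloxy)-2-[3,4-bis(benzyloxy)phenyl]-3,4-dihydro-2H-chromen-4-ylium (C4 benzylic cation) | c1ccccc1COc1ccc2c(c1)O[C@H](c1ccc(OCc3ccccc3)c(OCc3ccccc3)c1)C[CH+]2 | intermediate
11 | (2R,3R)-5,7-bis(benzyloxy)-8-{(2S,4R)-7-(benzyloxy)-2-[3,4-bis(benzyloxy)phenyl]-3,4-dihydro-2H-chromen-4-yl}-2-[3,4,5-tris(benzyloxy)phenyl]-3,4-dihydro-2H-chromen-3-ol | c1ccccc1COc1ccc2c(c1)O[C@H](c1ccc(OCc3ccccc3)c(OCc3ccccc3)c1)C[C@H]2c1c(OCc3ccccc3)cc(OCc3ccccc3)c2c1O[C@H](c1cc(OCc3ccccc3)c(OCc3ccccc3)c(OCc3ccccc3)c1)[C@H](O)C2 | intermediate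
12 | (2R,3R)-8-[(2S,4R)-2-(3,4-dihydroxyphenyl)-7-hydroxy-3,4-dihydro-2H-chromen-4-yl]-2-(3,4,5-trihydroxyphenyl)-3,4-dihydro-2H-chromene-3,5,7-triol | Oc1ccc2c(c1)O[C@H](c1ccc(O)c(O)c1)C[C@H]2c1c(O)cc(O)c2c1O[C@H](c1cc(O)c(O)c(O)c1)[C@H](O)C2 | target

**Step count and risks**

Total step count: 6. Longest linear sequence: 5 (steps 1, 2, 3, 5, 6).

Steps most likely to fail:

1. Step 5. Attack through C6 of ring D, attack on the wrong face of C4, proton loss from C3 of the cation to a flav-3-ene, and self-condensation of the cation with ring A of unreacted 7 may all compete. The fallback changes the leaving group and the mode of activation. It sets out from 7: thiolysis with benzyl mercaptan (cat. BF3·OEt2, CH2Cl2, −40 °C) should give (2S)-7-(benzyloxy)-4-(benzylsulfanyl)-2-[3,4-bis(benzyloxy)phenyl]-3,4-dihydro-2H-chromene F1 as a C4 mixture. F1 and 9 are then coupled with the thiophilic salt AgBF4 (THF, 0 °C), which generates the C4 electrophile irreversibly and without added protic acid. The fallback comes back to the route at 11.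

2. Step 3. Hydrogenolysis of benzyl ethers, reduction of benzenoid rings or insufficient facial discrimination at C2 may occur under the high-pressure hydrogenation. The fallback replaces hydrogenation by hydride conjugate reduction followed by a kinetic resolution. It sets out from 5: 1,4-reduction with LiBH(s-Bu)3 (THF, −78 °C) should give racemic 7-(benzyloxy)-2-[3,4-bis(benzyloxy)phenyl]-2,3-dihydro-4H-chromen-4-one F2. Asymmetric transfer hydrogenation of F2 with RuCl(p-cymene)[(S,S)-TsDPEN] or its antipode (HCO2H/Et3N) should reduce only the 2S enantiomer, which is 6, to the cis alcohol. The unreacted (2R)-7-(benzyloxy)-2-[3,4-bis(benzyloxy)phenyl]-2,3-dihydro-4H-chromen-4-one F3 is racemised with DBU through reversible ring opening to the chalcone and fed back. The fallback comes back to the route at 7.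

3. Step 2. O-acylation or double acylation of the enolate may compete, and fluoride displacement may be slow because the diketonate and the para benzyloxy group lower the electrophilicity of C8a. The fallback gives up the domino for a thermodynamically controlled ester condensation and a separate ring closure. It sets out from 1: Fischer esterification (MeOH, cat. H2SO4, reflux) should give methyl 4-(benzyloxy)-2-fluorobenzoate F4. Crossed Claisen condensation of F4 with 3 (NaH, THF, reflux, then acidic work-up) gives 4, now isolated. 4 is cyclised on its own (K2CO3, DMSO, 110 °C). The fallback comes back to the route at 5.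

**Further compounds**

F1 | step 5 | (2S)-7-(benzyloxy)-4-(benzylsulfanyl)-2-[3,4-bis(benzyloxy)phenyl]-3,4-dihydro-2H-chromene | c1ccccc1COc1ccc2c(c1)O[C@H](c1ccc(OCc3ccccc3)c(OCc3ccccc3)c1)CC2SCc1ccccc1
F2 | step 3 | racemic 7-(benzyloxy)-2-[3,4-bis(benzyloxy)phenyl]-2,3-dihydro-4H-chromen-4-one | O=C1CC(c2ccc(OCc3ccccc3)c(OCc3ccccc3)c2)Oc2cc(OCc3ccccc3)ccc21
F3 | step 3 | (2R)-7-(benzyloxy)-2-[3,4-bis(benzyloxy)phenyl]-2,3-dihydro-4H-chromen-4-one | O=C1C[C@H](c2ccc(OCc3ccccc3)c(OCc3ccccc3)c2)Oc2cc(OCc3ccccc3)ccc21
F4 | step 2 | methyl 4-(benzyloxy)-2-fluorobenzoate | COC(=O)c1ccc(OCc2ccccc2)cc1F
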